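**Retrosynthetic overview**
1. Target ⇒ global desilylation of a deca-silyl ether; the gallate is attached between the two flavan-forming sequences, so the two C3 hydroxyls never have to be told apart.
2. Both flavans are cut at the C2–aryl bond: a 1-bromo-8-iodobenzotropolone is arylated twice (C–I first, C–Br second) with one 3-silyloxy-2H-chromene by nickel/photoredox radical C(sp3)–H arylation (key step).
3. Each coupling product is an enol ether of a flavan-3-one; Ru-catalysed transfer hydrogenation with dynamic kinetic resolution sets C2 and C3 together (2R,3R, cis).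
4. Benzotropolone ⇒ oxidative condensation of 5-iodopyrogallol with 4-bromo-o-benzoquinone; chromene ⇒ photoredox radical cyclisation of an aryloxy bromoacetone made from resorcinol.
5. Ring order: chromene A/C rings (made separately) → benzotropolone bicycle → flavan on the seven-membered ring (then galloylated) → flavan on the benzo ring.

Assumption: silyl tropolone ethers are drawn as the 6-O-silyl isomer (O-to-O silyl shift makes the choice immaterial), the coupled enol ethers are used as C2-epimer mixtures, and the (R,R) catalyst antipode is taken as the one that delivers hydride to the Si face of C3 (otherwise its mirror image is used).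

**Route**

Step 1
Reactants: 1 resorcinol
Product: 2 1,3-bis(triisopropylsilyloxy)benzene
Conditions: TIPSCl (2.2 equiv), imidazole, DMF, rt
Reagents that add atoms: triisopropylsilyl chloride, CC(C)[Si](Cl)(C(C)C)C(C)C
Why: Standard imidazole-promoted phenol silylation; the bulky silyl ethers carry no weak C–H bonds, steer the next C–H borylation and come off with fluoride at the end.

Step 2
Reactants: 2 1,3-bis(triisopropylsilyloxy)benzene
Product: 4 3,5-bis(triisopropylsilyloxy)phenol, via arylboronic pinacol ester 3 (not isolated)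
Conditions: [Ir(OMe)(cod)]2 (1.5 mol %), dtbpy (3 mol %), B2pin2 (1.0 equiv), hexane, 80 °C; then Oxone (2KHSO5·KHSO4·K2SO4), acetone/H2O, rt
Reagents that add atoms: bis(pinacolato)diboron, CC1(C)OB(OC1(C)C)B1OC(C)(C)C(C)(C)O1; potassium peroxymonosulfate, [K+].[O-]S(=O)(=O)OO
Why: Sterically governed iridium-catalysed arene C–H borylation hits only C5 (the one C–H not next to a silyloxy group) and the boronate is oxidised in the same pot (one-pot borylation/oxidation to a phenol).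

Step 3
Reactants: 4 3,5-bis(triisopropylsilyloxy)phenol; 5 1,3-dibromoacetone
Product: 6 1-bromo-3-[3,5-bis(triisopropylsilyloxy)phenoxy]propan-2-one
Conditions: 5 (3 equiv), K2CO3 (1.1 equiv), dry acetone, 0 °C to rt
Reagents that add atoms: none
Why: Williamson ether synthesis on a reactive α-bromoketone; excess dibromoacetone suppresses double alkylation and aryl triisopropylsilyl ethers tolerate K2CO3 in dry acetone.

Step 4
Reactants: 6 1-bromo-3-[3,5-bis(triisopropylsilyloxy)phenoxy]propan-2-one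
Product: 7 5,7-bis(triisopropylsilyloxy)chroman-3-one
Conditions: fac-Ir(ppy)3 (1 mol %), 2,6-lutidine (2 equiv), degassed MeCN, 450 nm LEDs, rt
Reagents that add atoms: none
Why: Photoredox homolytic aromatic substitution: the excited iridium complex reduces the C–Br bond, the electrophilic α-keto radical adds to the electron-rich ortho carbon (six-membered ring) and oxidation/deprotonation rearomatises, avoiding the acid-promoted cyclodehydration of aryloxyacetones to benzofurans.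

Step 5
Reactants: 7 5,7-bis(triisopropylsilyloxy)chroman-3-one
Product: 8 3-(triethylsilyloxy)-5,7-bis(triisopropylsilyloxy)-2H-chromene
Conditions: TESOTf (1.2 equiv), Et3N (2 equiv), CH2Cl2, −78 to 0 °C
Reagents that add atoms: triethylsilyl trifluoromethanesulfonate, CC[Si](CC)(CC)OS(=O)(=O)C(F)(F)F
Why: Soft enolisation gives the arene-conjugated (C3=C4) enol silyl ether, as with 2-tetralones, which leaves C2 as the only sp3 C–H position of the heterocycle.

Step 6
Reactants: 9 1,3-dimethoxybenzene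
Product: 12 2,6-dimethoxyphenol, via 2,6-dimethoxyphenyllithium 10 (not isolated), via dimethyl (2,6-dimethoxyphenyl)boronate 11 (not isolated)
Conditions: n-BuLi, THF, 0 °C to rt; B(OMe)3, −78 °C to rt; then AcOH, 30% H2O2, 0 °C to rt
Reagents that add atoms: n-butyllithium, [Li]CCCC; trimethyl borate, COB(OC)OC; hydrogen peroxide, OO
Why: Directed ortho-metalation between the two methoxy groups followed by borylation and oxidation of the C–B bond installs the third oxygen of the pyrogallol pattern.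

Step 7
Reactants: 12 2,6-dimethoxyphenol
Product: 13 4-iodo-2,6-dimethoxyphenol
Conditions: NIS (1.05 equiv), MeCN, 0 °C to rt
Reagents that add atoms: N-iodosuccinimide, O=C1CCC(=O)N1I
Why: Electrophilic aromatic iodination goes para to the free phenol because both ortho positions are blocked.

Step 8
Reactants: 13 4-iodo-2,6-dimethoxyphenol
Product: 14 5-iodobenzene-1,2,3-triol
Conditions: BBr3 (3.3 equiv), CH2Cl2, −78 °C to rt; H2O quench; handled under argon
Reagents that add atoms: none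
Why: Lewis-acid cleavage of the two aryl methyl ethers with BBr3 leaves the aryl iodide untouched.

Step 9
Reactants: 14 5-iodobenzene-1,2,3-triol
Product: 15 5-iodo-1,2,3-tris(tert-butyldimethylsilyloxy)benzene
Conditions: TBSCl (3.6 equiv), imidazole, DMF, rt
Reagents that add atoms: tert-butyldimethylsilyl chloride, CC(C)(C)[Si](C)(C)Cl
Why: Exhaustive phenol silylation gives the fluoride-labile protection needed on the future galloyl group.

Step 10
Reactants: 15 5-iodo-1,2,3-tris(tert-butyldimethylsilyloxy)benzene; 16 carbon dioxide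
Product: 18 3,4,5-tris(tert-butyldimethylsilyloxy)benzoic acid, via arylmagnesium chloride 17 (not isolated)
Conditions: i-PrMgCl·LiCl, THF, −20 to 0 °C; CO2 (gas), −20 °C to rt; cold 1 M HCl work-up
Reagents that add atoms: isopropylmagnesium chloride–lithium chloride, CC(C)[Mg]Cl.[Li+].[Cl-]
Why: Iodine–magnesium exchange followed by carboxylation of the aryl Grignard reagent gives the protected gallic acid.

Step 11
Reactants: 19 catechol
Product: 20 4-bromobenzene-1,2-diol
Conditions: NBS (1.0 equiv), HBF4·OEt2, MeCN, −30 °C to rt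
Reagents that add atoms: N-bromosuccinimide, O=C1CCC(=O)N1Br
Why: Acid-promoted electrophilic bromination of catechol is selective for the position para to a hydroxyl group.

Step 12
Reactants: 20 4-bromobenzene-1,2-diol; 14 5-iodobenzene-1,2,3-triol
Product: 22 1-bromo-3,4,6-trihydroxy-8-iodo-5H-benzo[7]annulen-5-one, via 4-bromo-1,2-benzoquinone 21 (not isolated)
Conditions: 20 (3 equiv), NaIO4 (3 equiv), MeCN/H2O, 0 °C, 10 min; then 14 (1 equiv), pH 5 acetate buffer/MeCN, 0 °C to rt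
Reagents that add atoms: none
Why: Purpurogallin-type oxidative condensation (conjugate addition of the pyrogallol to C5 of the o-quinone, reoxidation by excess quinone, closure to a bicyclo[3.2.1]octane and oxidative decarboxylation) builds the benzotropolone with iodine at C8 and bromine at C1, the positions the two flavans occupy in the target.

Step 13
Reactants: 22 1-bromo-3,4,6-trihydroxy-8-iodo-5H-benzo[7]annulen-5-one
Product: 23 1-bromo-8-iodo-3,4,6-tris(triisopropylsilyloxy)-5H-benzo[7]annulen-5-one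
Conditions: TIPSOTf (3.6 equiv), 2,6-lutidine, CH2Cl2, 0 °C to rt
Reagents that add atoms: triisopropylsilyl trifluoromethanesulfonate, CC(C)[Si](OS(=O)(=O)C(F)(F)F)(C(C)C)C(C)C
Why: The silyl triflate silylates even the chelated peri hydroxyl and the tropolone hydroxyl, masking every acidic or metal-binding OH before nickel catalysis.

Step 14 (key step)
Reactants: 23 1-bromo-8-iodo-3,4,6-tris(triisopropylsilyloxy)-5H-benzo[7]annulen-5-one; 8 3-(triethylsilyloxy)-5,7-bis(triisopropylsilyloxy)-2H-chromene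
Product: 24 racemic 1-bromo-8-[3-(triethylsilyloxy)-5,7-bis(triisopropylsilyloxy)-2H-chromen-2-yl]-3,4,6-tris(triisopropylsilyloxy)-5H-benzo[7]annulen-5-one
Conditions: 8 (3 equiv), NiBr2(dme) (10 mol %), dtbbpy (12 mol %), Ir[dF(CF3)ppy]2(dtbbpy)PF6 (2 mol %), 2,4,6-collidine (2 equiv), degassed DME, 456 nm LEDs, 25 °C
Reagents that add atoms: none
Why: Proposed new method: the excited iridium photocatalyst oxidises the electron-rich enol silyl ether 8 to its radical cation, collidine removes the acidified C2–H (the only sp3 C–H of the ring) to give an oxygen-stabilised allyl radical, and this radical is captured by the aryl–nickel iodide formed by oxidative addition of zerovalent nickel into the C–I bond (faster than into C–Br), so reductive elimination forges the flavan C2–aryl bond; attack at C2 rather than C4 is expected because C4 is shielded by the peri 5-silyloxy group and C2 attack keeps the styrenyl enol ether; closest precedents are photoredox allylic C–H functionalisation of enol silyl ethers by radical-cation deprotonation and nickel/photoredox C(sp3)–H arylation of ethers and allylic positions; C2 is formed racemic and is corrected in step 15.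

Step 15
Reactants: 24 racemic 1-bromo-8-[3-(triethylsilyloxy)-5,7-bis(triisopropylsilyloxy)-2H-chromen-2-yl]-3,4,6-tris(triisopropylsilyloxy)-5H-benzo[7]annulen-5-one
Product: 26 (2R,3R)-2-[1-bromo-5-oxo-3,4,6-tris(triisopropylsilyloxy)-5H-benzo[7]annulen-8-yl]-5,7-bis(triisopropylsilyloxy)chroman-3-ol, via flavan-3-one 25 (not isolated)
Conditions: RuCl(p-cymene)[(R,R)-TsDPEN] (5 mol %), HCO2H/Et3N (5:2), MeOH (5 equiv), EtOAc, 40 °C, argon
Reagents that add atoms: none
Why: Formic acid protodesilylates the enol ether to the flavan-3-one, whose C2 epimerises quickly through the enol under Et3N, and Noyori–Ikariya asymmetric transfer hydrogenation with dynamic kinetic resolution reduces only the (2R)-ketone by hydride delivery to the Si face of C3 anti to the C2 aryl group, giving the 2,3-cis (2R,3R) alcohol.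

Step 16
Reactants: 26 (2R,3R)-2-[1-bromo-5-oxo-3,4,6-tris(triisopropylsilyloxy)-5H-benzo[7]annulen-8-yl]-5,7-bis(triisopropylsilyloxy)chroman-3-ol; 18 3,4,5-tris(tert-butyldimethylsilyloxy)benzoic acid
Product: 27 (2R,3R)-2-[1-bromo-5-oxo-3,4,6-tris(triisopropylsilyloxy)-5H-benzo[7]annulen-8-yl]-5,7-bis(triisopropylsilyloxy)chroman-3-yl 3,4,5-tris(tert-butyldimethylsilyloxy)benzoate
Conditions: 18 (1.5 equiv), EDC·HCl (2 equiv), DMAP (0.5 equiv), CH2Cl2, rt
Reagents that add atoms: none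
Why: Steglich esterification of the only free hydroxyl in the molecule places the gallate on the flavan of the seven-membered ring without any selectivity problem and without touching the stereocentres.

Step 17 (key step, second use)
Reactants: 27 (2R,3R)-2-[1-bromo-5-oxo-3,4,6-tris(triisopropylsilyloxy)-5H-benzo[7]annulen-8-yl]-5,7-bis(triisopropylsilyloxy)chroman-3-yl 3,4,5-tris(tert-butyldimethylsilyloxy)benzoate; 8 3-(triethylsilyloxy)-5,7-bis(triisopropylsilyloxy)-2H-chromene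
Product: 28 (2R,3R)-2-{5-oxo-1-[3-(triethylsilyloxy)-5,7-bis(triisopropylsilyloxy)-2H-chromen-2-yl]-3,4,6-tris(triisopropylsilyloxy)-5H-benzo[7]annulen-8-yl}-5,7-bis(triisopropylsilyloxy)chroman-3-yl 3,4,5-tris(tert-butyldimethylsilyloxy)benzoate (both epimers at the new chromene C2)
Conditions: 8 (3 equiv), NiBr2(dme) (15 mol %), dtbbpy (18 mol %), Ir[dF(CF3)ppy]2(dtbbpy)PF6 (2 mol %), 2,4,6-collidine (2 equiv), degassed DME, 456 nm LEDs, 30 °C
Reagents that add atoms: none
Why: Proposed new method: the same radical-cation deprotonation/nickel arylation as in step 14 now engages the remaining C–Br bond, and because the radical is made by selective one-electron oxidation of the most electron-rich π system (8) rather than by an indiscriminate hydrogen-atom abstractor, the benzylic C–H bonds of the first flavan stay intact; closest precedent is nickel/photoredox C(sp3)–H arylation with aryl bromides; the new C2 is unselective and is corrected in step 18.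

Step 18
Reactants: 28 (2R,3R)-2-{5-oxo-1-[3-(triethylsilyloxy)-5,7-bis(triisopropylsilyloxy)-2H-chromen-2-yl]-3,4,6-tris(triisopropylsilyloxy)-5H-benzo[7]annulen-8-yl}-5,7-bis(triisopropylsilyloxy)chroman-3-yl 3,4,5-tris(tert-butyldimethylsilyloxy)benzoate
Product: 30 (2R,3R)-2-{1-[(2R,3R)-3-hydroxy-5,7-bis(triisopropylsilyloxy)chroman-2-yl]-5-oxo-3,4,6-tris(triisopropylsilyloxy)-5H-benzo[7]annulen-8-yl}-5,7-bis(triisopropylsilyloxy)chroman-3-yl 3,4,5-tris(tert-butyldimethylsilyloxy)benzoate, via flavan-3-one 29 (not isolated)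
Conditions: RuCl(p-cymene)[(R,R)-TsDPEN] (5 mol %), HCO2H/Et3N (5:2), MeOH (5 equiv), EtOAc, 40 °C, argon
Reagents that add atoms: none
Why: In situ protodesilylation and Noyori–Ikariya transfer hydrogenation with dynamic kinetic resolution, as in step 15, set the second flavan as (2R,3R)-cis under catalyst control, while the first flavan has no ketone and cannot epimerise.

Step 19
Reactants: 30 (2R,3R)-2-{1-[(2R,3R)-3-hydroxy-5,7-bis(triisopropylsilyloxy)chroman-2-yl]-5-oxo-3,4,6-tris(triisopropylsilyloxy)-5H-benzo[7]annulen-8-yl}-5,7-bis(triisopropylsilyloxy)chroman-3-yl 3,4,5-tris(tert-butyldimethylsilyloxy)benzoate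
Product: 31 theaflavin 3-gallate (CNP0488827.1)
Conditions: TBAF/AcOH (1:1, 12 equiv), THF, 0 °C to rt, argon
Reagents that add atoms: none
Why: Acetic-acid-buffered fluoride cleaves all ten aryl and tropolone silyl ethers under near-neutral conditions that spare the gallate ester, the benzotropolone and the four stereocentres.

**Compound list**
1 | resorcinol | Oc1cccc(O)c1 | starting material
2 | 1,3-bis(triisopropylsilyloxy)benzene | CC(C)[Si](C(C)C)(C(C)C)Oc1cccc(O[Si](C(C)C)(C(C)C)C(C)C)c1 | intermediate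
3 | 2-[3,5-bis(triisopropylsilyloxy)phenyl]-4,4,5,5-tetramethyl-1,3,2-dioxaborolane | CC(C)[Si](C(C)C)(C(C)C)Oc1cc(O[Si](C(C)C)(C(C)C)C(C)C)cc(B2OC(C)(C)C(C)(C)O2)c1 | intermediate
4 | 3,5-bis(triisopropylsilyloxy)phenol | Oc1cc(O[Si](C(C)C)(C(C)C)C(C)C)cc(O[Si](C(C)C)(C(C)C)C(C)C)c1 | intermediate
5 | 1,3-dibromoacetone | BrCC(=O)CBr | starting material
6 | 1-bromo-3-[3,5-bis(triisopropylsilyloxy)phenoxy]propan-2-one | BrCC(=O)COc1cc(O[Si](C(C)C)(C(C)C)C(C)C)cc(O[Si](C(C)C)(C(C)C)C(C)C)c1 | intermediate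
7 | 5,7-bis(triisopropylsilyloxy)chroman-3-one | O=C1COc2cc(O[Si](C(C)C)(C(C)C)C(C)C)cc(O[Si](C(C)C)(C(C)C)C(C)C)c2C1 | intermediate
8 | 3-(triethylsilyloxy)-5,7-bis(triisopropylsilyloxy)-2H-chromene | CC[Si](CC)(CC)OC1=Cc2c(O[Si](C(C)C)(C(C)C)C(C)C)cc(O[Si](C(C)C)(C(C)C)C(C)C)cc2OC1 | intermediate
9 | 1,3-dimethoxybenzene | COc1cccc(OC)c1 | starting material
10 | 2,6-dimethoxyphenyllithium | [Li]c1c(OC)cccc1OC | intermediate
11 | dimethyl (2,6-dimethoxyphenyl)boronate | COB(OC)c1c(OC)cccc1OC | intermediate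
12 | 2,6-dimethoxyphenol | COc1cccc(OC)c1O | intermediate
13 | 4-iodo-2,6-dimethoxyphenol | COc1cc(I)cc(OC)c1O | intermediate
14 | 5-iodobenzene-1,2,3-triol | Oc1cc(I)cc(O)c1O | intermediate
15 | 5-iodo-1,2,3-tris(tert-butyldimethylsilyloxy)benzene | CC(C)(C)[Si](C)(C)Oc1cc(I)cc(O[Si](C)(C)C(C)(C)C)c1O[Si](C)(C)C(C)(C)C | intermediate
16 | carbon dioxide | O=C=O | starting material
17 | [3,4,5-tris(tert-butyldimethylsilyloxy)phenyl]magnesium chloride | Cl[Mg]c1cc(O[Si](C)(C)C(C)(C)C)c(O[Si](C)(C)C(C)(C)C)c(O[Si](C)(C)C(C)(C)C)c1 | intermediate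
18 | 3,4,5-tris(tert-butyldimethylsilyloxy)benzoic acid | OC(=O)c1cc(O[Si](C)(C)C(C)(C)C)c(O[Si](C)(C)C(C)(C)C)c(O[Si](C)(C)C(C)(C)C)c1 | intermediate
19 | catechol | Oc1ccccc1O | starting material
20 | 4-bromobenzene-1,2-diol | Oc1ccc(Br)cc1O | intermediate
21 | 4-bromo-1,2-benzoquinone | O=C1C=CC(Br)=CC1=O | intermediate
22 | 1-bromo-3,4,6-trihydroxy-8-iodo-5H-benzo[7]annulen-5-one | O=c1c(O)cc(I)cc2c(Br)cc(O)c(O)c12 | intermediate
23 | 1-bromo-8-iodo-3,4,6-tris(triisopropylsilyloxy)-5H-benzo[7]annulen-5-one | O=c1c(O[Si](C(C)C)(C(C)C)C(C)C)cc(I)cc2c(Br)cc(O[Si](C(C)C)(C(C)C)C(C)C)c(O[Si](C(C)C)(C(C)C)C(C)C)c12 | intermediate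
24 | racemic 1-bromo-8-[3-(triethylsilyloxy)-5,7-bis(triisopropylsilyloxy)-2H-chromen-2-yl]-3,4,6-tris(triisopropylsilyloxy)-5H-benzo[7]annulen-5-one | O=c1c(O[Si](C(C)C)(C(C)C)C(C)C)cc(C3Oc4cc(O[Si](C(C)C)(C(C)C)C(C)C)cc(O[Si](C(C)C)(C(C)C)C(C)C)c4C=C3O[Si](CC)(CC)CC)cc2c(Br)cc(O[Si](C(C)C)(C(C)C)C(C)C)c(O[Si](C(C)C)(C(C)C)C(C)C)c12 | intermediate
25 | 2-[1-bromo-5-oxo-3,4,6-tris(triisopropylsilyloxy)-5H-benzo[7]annulen-8-yl]-5,7-bis(triisopropylsilyloxy)chroman-3-one (C2 epimerising) | O=c1c(O[Si](C(C)C)(C(C)C)C(C)C)cc(C3Oc4cc(O[Si](C(C)C)(C(C)C)C(C)C)cc(O[Si](C(C)C)(C(C)C)C(C)C)c4CC3=O)cc2c(Br)cc(O[Si](C(C)C)(C(C)C)C(C)C)c(O[Si](C(C)C)(C(C)C)C(C)C)c12 | intermediate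
26 | (2R,3R)-2-[1-bromo-5-oxo-3,4,6-tris(triisopropylsilyloxy)-5H-benzo[7]annulen-8-yl]-5,7-bis(triisopropylsilyloxy)chroman-3-ol | O[C@@H]1Cc2c(O[Si](C(C)C)(C(C)C)C(C)C)cc(O[Si](C(C)C)(C(C)C)C(C)C)cc2O[C@@H]1c1cc(O[Si](C(C)C)(C(C)C)C(C)C)c(=O)c2c(O[Si](C(C)C)(C(C)C)C(C)C)c(O[Si](C(C)C)(C(C)C)C(C)C)cc(Br)c2c1 | intermediate
27 | (2R,3R)-2-[1-bromo-5-oxo-3,4,6-tris(triisopropylsilyloxy)-5H-benzo[7]annulen-8-yl]-5,7-bis(triisopropylsilyloxy)chroman-3-yl 3,4,5-tris(tert-butyldimethylsilyloxy)benzoate | O=C(O[C@@H]1Cc2c(O[Si](C(C)C)(C(C)C)C(C)C)cc(O[Si](C(C)C)(C(C)C)C(C)C)cc2O[C@@H]1c1cc(O[Si](C(C)C)(C(C)C)C(C)C)c(=O)c2c(O[Si](C(C)C)(C(C)C)C(C)C)c(O[Si](C(C)C)(C(C)C)C(C)C)cc(Br)c2c1)c1cc(O[Si](C)(C)C(C)(C)C)c(O[Si](C)(C)C(C)(C)C)c(O[Si](C)(C)C(C)(C)C)c1 | intermediate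
28 | compound 27 with Br replaced by a 3-(triethylsilyloxy)-5,7-bis(triisopropylsilyloxy)-2H-chromen-2-yl group (both C2 epimers) | O=C(O[C@@H]1Cc2c(O[Si](C(C)C)(C(C)C)C(C)C)cc(O[Si](C(C)C)(C(C)C)C(C)C)cc2O[C@@H]1c1cc(O[Si](C(C)C)(C(C)C)C(C)C)c(=O)c2c(O[Si](C(C)C)(C(C)C)C(C)C)c(O[Si](C(C)C)(C(C)C)C(C)C)cc(C3Oc4cc(O[Si](C(C)C)(C(C)C)C(C)C)cc(O[Si](C(C)C)(C(C)C)C(C)C)c4C=C3O[Si](CC)(CC)CC)c2c1)c1cc(O[Si](C)(C)C(C)(C)C)c(O[Si](C)(C)C(C)(C)C)c(O[Si](C)(C)C(C)(C)C)c1 | intermediate
29 | compound 27 with Br replaced by a 3-oxo-5,7-bis(triisopropylsilyloxy)chroman-2-yl group (C2 epimerising) | O=C(O[C@@H]1Cc2c(O[Si](C(C)C)(C(C)C)C(C)C)cc(O[Si](C(C)C)(C(C)C)C(C)C)cc2O[C@@H]1c1cc(O[Si](C(C)C)(C(C)C)C(C)C)c(=O)c2c(O[Si](C(C)C)(C(C)C)C(C)C)c(O[Si](C(C)C)(C(C)C)C(C)C)cc(C3Oc4cc(O[Si](C(C)C)(C(C)C)C(C)C)cc(O[Si](C(C)C)(C(C)C)C(C)C)c4CC3=O)c2c1)c1cc(O[Si](C)(C)C(C)(C)C)c(O[Si](C)(C)C(C)(C)C)c(O[Si](C)(C)C(C)(C)C)c1 | intermediate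
30 | (2R,3R)-2-{1-[(2R,3R)-3-hydroxy-5,7-bis(triisopropylsilyloxy)chroman-2-yl]-5-oxo-3,4,6-tris(triisopropylsilyloxy)-5H-benzo[7]annulen-8-yl}-5,7-bis(triisopropylsilyloxy)chroman-3-yl 3,4,5-tris(tert-butyldimethylsilyloxy)benzoate | O=C(O[C@@H]1Cc2c(O[Si](C(C)C)(C(C)C)C(C)C)cc(O[Si](C(C)C)(C(C)C)C(C)C)cc2O[C@@H]1c1cc(O[Si](C(C)C)(C(C)C)C(C)C)c(=O)c2c(O[Si](C(C)C)(C(C)C)C(C)C)c(O[Si](C(C)C)(C(C)C)C(C)C)cc([C@H]3Oc4cc(O[Si](C(C)C)(C(C)C)C(C)C)cc(O[Si](C(C)C)(C(C)C)C(C)C)c4C[C@H]3O)c2c1)c1cc(O[Si](C)(C)C(C)(C)C)c(O[Si](C)(C)C(C)(C)C)c(O[Si](C)(C)C(C)(C)C)c1 | intermediate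
31 | theaflavin 3-gallate: (2R,3R)-2-{3,4,6-trihydroxy-5-oxo-1-[(2R,3R)-3,5,7-trihydroxychroman-2-yl]-5H-benzo[7]annulen-8-yl}-5,7-dihydroxychroman-3-yl 3,4,5-trihydroxybenzoate | O=C(O[C@@H]1Cc2c(O)cc(O)cc2O[C@@H]1c1cc(=O)c(O)c2c(O)c(O)cc([C@H]3Oc4cc(O)cc(O)c4C[C@H]3O)c2c1)c1cc(O)c(O)c(O)c1 | target

**Step count and risks**

Total: 19 steps. Longest linear sequence: 11 steps (steps 1–5 then 14–19; equally steps 6–8, 12, 13 then 14–19).

The three steps most likely to fail:

The first is step 14. The radical C–H arylation is untested: coupling could occur at C4 instead of C2, the product enol ether could be over-oxidised, and the silylated tropolone may absorb the light. The fallback sets out from 23 and 8 and makes the same bond by two-electron chemistry. Iodine–magnesium exchange on 23 (i-PrMgCl·LiCl, THF, −40 °C, C–Br untouched) gives [1-bromo-5-oxo-3,4,6-tris(triisopropylsilyloxy)-5H-benzo[7]annulen-8-yl]magnesium chloride F1. Hydride abstraction from C2 of 8 with Ph3CBF4 (CH2Cl2, −40 °C) gives 3-(triethylsilyloxy)-5,7-bis(triisopropylsilyloxy)chromenylium tetrafluoroborate F2. Addition of the Grignard reagent to C2 of this benzopyrylium ion at −78 °C returns to the route at 24.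

The second is step 17. Oxidative addition is slower at the peri-hindered, electron-rich C–Br bond, and the substrate already carries a complete flavan. The fallback sets out from 27 and 8. Miyaura borylation of 27 (B2pin2, PdCl2(dppf), KOAc, dioxane, 80 °C) gives the pinacol boronate (2R,3R)-2-[5-oxo-1-(4,4,5,5-tetramethyl-1,3,2-dioxaborolan-2-yl)-3,4,6-tris(triisopropylsilyloxy)-5H-benzo[7]annulen-8-yl]-5,7-bis(triisopropylsilyloxy)chroman-3-yl 3,4,5-tris(tert-butyldimethylsilyloxy)benzoate F3. DDQ in CH2Cl2/EtOH converts 8 into the chromene acetal 2-ethoxy-3-(triethylsilyloxy)-5,7-bis(triisopropylsilyloxy)-2H-chromene F4. Nickel-catalysed acetal–boronate coupling (Ni(cod)2, PPh3, K3PO4, dioxane/H2O, via an oxocarbenium/allylnickel intermediate; no aryl halide is left to interfere) returns to the route at 28.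

The third is step 12. With a halogenated o-quinone, ipso attack at the bromine-bearing carbon and self-condensation of 14 can compete with the crossed condensation. The fallback sets out from 20 and 14 and puts a trimethylsilyl placeholder where the bromine must end up:
- 20 is silylated (TBSCl, imidazole) to 4-bromo-1,2-bis(tert-butyldimethylsilyloxy)benzene F5.
- Bromine–lithium exchange (t-BuLi, THF, −78 °C) gives [3,4-bis(tert-butyldimethylsilyloxy)phenyl]lithium F6, which is quenched with TMSCl to [3,4-bis(tert-butyldimethylsilyloxy)phenyl]trimethylsilane F7.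
- TBAF/AcOH frees 4-(trimethylsilyl)benzene-1,2-diol F8.
- NaIO4 oxidises it to 4-(trimethylsilyl)-1,2-benzoquinone F9, which behaves like the classical 4-alkyl-o-quinones and condenses with 14 to 3,4,6-trihydroxy-8-iodo-1-(trimethylsilyl)-5H-benzo[7]annulen-5-one F10.
- TIPSOTf/2,6-lutidine gives 8-iodo-1-(trimethylsilyl)-3,4,6-tris(triisopropylsilyloxy)-5H-benzo[7]annulen-5-one F11.
- Ipso-bromodesilylation (NBS, MeCN, 0 °C) returns to the route at 23.

Further compounds
F1 | step 14 | [1-bromo-5-oxo-3,4,6-tris(triisopropylsilyloxy)-5H-benzo[7]annulen-8-yl]magnesium chloride | Cl[Mg]c1cc(O[Si](C(C)C)(C(C)C)C(C)C)c(=O)c2c(O[Si](C(C)C)(C(C)C)C(C)C)c(O[Si](C(C)C)(C(C)C)C(C)C)cc(Br)c2c1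
F2 | step 14 | 3-(triethylsilyloxy)-5,7-bis(triisopropylsilyloxy)chromenylium tetrafluoroborate | CC[Si](CC)(CC)Oc1cc2c(O[Si](C(C)C)(C(C)C)C(C)C)cc(O[Si](C(C)C)(C(C)C)C(C)C)cc2[o+]c1.F[B-](F)(F)F
F3 | step 17 | (2R,3R)-2-[5-oxo-1-(4,4,5,5-tetramethyl-1,3,2-dioxaborolan-2-yl)-3,4,6-tris(triisopropylsilyloxy)-5H-benzo[7]annulen-8-yl]-5,7-bis(triisopropylsilyloxy)chroman-3-yl 3,4,5-tris(tert-butyldimethylsilyloxy)benzoate | O=C(O[C@@H]1Cc2c(O[Si](C(C)C)(C(C)C)C(C)C)cc(O[Si](C(C)C)(C(C)C)C(C)C)cc2O[C@@H]1c1cc(O[Si](C(C)C)(C(C)C)C(C)C)c(=O)c2c(O[Si](C(C)C)(C(C)C)C(C)C)c(O[Si](C(C)C)(C(C)C)C(C)C)cc(B3OC(C)(C)C(C)(C)O3)c2c1)c1cc(O[Si](C)(C)C(C)(C)C)c(O[Si](C)(C)C(C)(C)C)c(O[Si](C)(C)C(C)(C)C)c1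
F4 | step 17 | 2-ethoxy-3-(triethylsilyloxy)-5,7-bis(triisopropylsilyloxy)-2H-chromene | CCOC1Oc2cc(O[Si](C(C)C)(C(C)C)C(C)C)cc(O[Si](C(C)C)(C(C)C)C(C)C)c2C=C1O[Si](CC)(CC)CC
F5 | step 12 | 4-bromo-1,2-bis(tert-butyldimethylsilyloxy)benzene | CC(C)(C)[Si](C)(C)Oc1ccc(Br)cc1O[Si](C)(C)C(C)(C)C
F6 | step 12 | [3,4-bis(tert-butyldimethylsilyloxy)phenyl]lithium | [Li]c1ccc(O[Si](C)(C)C(C)(C)C)c(O[Si](C)(C)C(C)(C)C)c1
F7 | step 12 | [3,4-bis(tert-butyldimethylsilyloxy)phenyl]trimethylsilane | C[Si](C)(C)c1ccc(O[Si](C)(C)C(C)(C)C)c(O[Si](C)(C)C(C)(C)C)c1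
F8 | step 12 | 4-(trimethylsilyl)benzene-1,2-diol | C[Si](C)(C)c1ccc(O)c(O)c1
F9 | step 12 | 4-(trimethylsilyl)-1,2-benzoquinone | C[Si](C)(C)C1=CC(=O)C(=O)C=C1
F10 | step 12 | 3,4,6-trihydroxy-8-iodo-1-(trimethylsilyl)-5H-benzo[7]annulen-5-one | O=c1c(O)cc(I)cc2c([Si](C)(C)C)cc(O)c(O)c12
F11 | step 12 | 8-iodo-1-(trimethylsilyl)-3,4,6-tris(triisopropylsilyloxy)-5H-benzo[7]annulen-5-one | O=c1c(O[Si](C(C)C)(C(C)C)C(C)C)cc(I)cc2c([Si](C)(C)C)cc(O[Si](C(C)C)(C(C)C)C(C)C)c(O[Si](C(C)C)(C(C)C)C(C)C)c12
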